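In this closed, stirred vessel Z and G turn L into E and D into X. With each enantiomer taken as first order, Z and G cancel in one ratio: the logarithm of the fraction of L left over that of D left, D being the balance of the readings.

| flask | L | D | G | Z | remark | time |
|---|---|---|---|---|---|---|
| delta | 0.20 M | 0.20 M | 1.5 equiv | 0.47 mol% | run made earlier |  |
| zeta | 0.20 M | 0.20 M | 1.5 equiv | 1.9 mol% | run made earlier |  |
| flask | 0.20 M | 0.20 M | 1.50 equiv | 0.95 mol% |  | 8.0 h |

| run | time / h | E / % | X / % | L / % |
|---|---|---|---|---|
| delta | 0.667 | 0 | 0.7 | 48.3 |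
| delta | 1.00 | 2.1 | 0.3 | 49.2 |
| delta | 1.33 | 3.0 | 2.6 | 47.3 |
| delta | 2.50 | 3.6 | 3.0 | 45.8 |
| delta | 3.00 | 5.0 | 3.6 | 43.3 |
| delta | 5.00 | 6.5 | 4.0 | 43.1 |
| delta | 8.00 | 9.3 | 7.0 | 39.2 |
| zeta | 1.00 | 8.0 | 2.3 | 40.7 |
| zeta | 2.50 | 12.6 | 7.7 | 35.9 |
| zeta | 3.00 | 14.5 | 12.5 | 33.3 |
| zeta | 5.00 | 18.9 | 14.7 | 29.3 |
| zeta | 6.00 | 20.9 | 13.8 | 27.9 |
| zeta | 8.00 | 20.6 | 17.5 | 26.2 |

(scatter of a reading: 1 percentage point)

- Z is single-handed; L and D are mirror images of each other, charged as a racemate, each of them at the stated concentration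
- the analysis behind the earlier runs scatters by 1 percentage point, standard deviation
- an excess is the difference of the two amounts in percent of their sum
- an excess is below zero if the other one leads

1. excess of E over X in the product at 10 min
2. excess of E over X in the product at 8.0 h
3. part of the L and D charged together that has reacted at 8.0 h

At 8.0 h this ratio reads 2.09 in delta and 1.92 in zeta, so we carry 2.00, the selectivity factor: how much faster L is taken than D. Fresh product carries that ratio, so the excess of E over X starts at the factor less one over the factor plus one, 33.4 %, our figure for the flask at 10 min.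

Is one number enough? In zeta at 8.0 h, D stands above L by 9.5 percentage points, yet E stands above X by 3.1 points, and delta shows 5.3 points against 2.3 points. We read this as E passing into X. The two runs kept a mean share of 0.380 of that gap at the same clock time, which puts the flask at 12.7 % at 8.0 h.

The forecast says 65 %, 10 % and 30 %, and reads the runs as “a selective burst of a few turnovers”.

The flask gives 28.1 %, 12.3 % and 25.4 %.

    E ⇌ X (k = 0.0680 h⁻¹)
    G + Z + D → Z + X (k = 100 M⁻² h⁻¹)
    Z → J (k = 0.0730 h⁻¹)
    G ⇌ Q (K = 18.0, k = 0.0710 h⁻¹)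
    G + Z + L → Z + E (k = 180 M⁻² h⁻¹)

Our 33.4 % stands 5.3 points above the flask's early excess, and our 12.7 % stands 0.40 points above its late one. The flask's remainders, 68 % of L and 81 % of D, give a factor of 1.80, beside the carried 2.00. The neighbouring flask with 3.8 mol% of Z leaves 38 % of L and 59 % of D, which gives 1.80; its excess is 27.6 % at 10 min and 8.28 % at 8.0 h, with 51.4 % reacted.

(The runs come from a simulation for substances that don't exist; noise was put on by code.)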